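**Assumptions (one line each)**
- Ferugin is taken exactly as the SMILES: (3R,3aS,4S,7S,8aR)-3,7-dihydroxy-8a-methyl-6-methylidene-3-(propan-2-yl)decahydroazulen-4-yl 4-hydroxybenzoate (trans-fused; azulene numbering is used below).
- Compounds 1, 2, 7 and 12 are taken as catalogue items; the chiral Cu–NHC catalyst in step 2 is used in the antipode that gives (R)-6.
- The route is a design based on known reaction types; it has not been run.

**Retrosynthetic overview**
1. Ferugin ⇒ phenol-TBS ether 15; the C4 ester is installed before the third hydroxyl exists, so no OH differentiation is needed.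
2. The seven-membered ring is formed last: C6–C7 bond by intramolecular Nozaki–Hiyama–Kishi (NHK) addition of a 2-bromoallyl unit to a C7 aldehyde, which gives the 6-methylidene-7-ol directly.
3. C3 carbinol ⇒ isopropyl-cerium addition to a cyclopentanone; C3a–C4 bond ⇒ anti aldol of a regiodefined enolate with 3-bromobut-3-enal.
4. C8a quaternary centre ⇒ Cu-catalysed asymmetric conjugate addition of Me3Al to a 3-substituted cyclopentenone, with the enolate trapped as a silyl enol ether.
5. The five-membered ring is carried in from 3-ethoxycyclopent-2-enone; it is never formed in the route.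

**Route**

Step 1
Reactants: 1, 3-ethoxycyclopent-2-en-1-one; 2, (1,3-dioxolan-2-ylmethyl)magnesium bromide
Product: 3, 3-(1,3-dioxolan-2-ylmethyl)cyclopent-2-en-1-one
Conditions: 2 (1.5 equiv), CeCl3, THF, 0 °C → rt; then 1 M HCl, 0 °C, 10 min
Reagents that add atoms: 2, Br[Mg]CC1OCCO1; water, O (supplies the new carbonyl oxygen on hydrolysis)
Why: Stork–Danheiser sequence (1,2-addition to the vinylogous ester, then acid hydrolysis/dehydration) transposes the enone and puts the masked CH2CHO arm on the β-carbon; no stereocentre is formed.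

Step 2
Reactants: 3; 4, trimethylaluminium; 5, triethylsilyl triflate
Product: 6, (R)-{[3-(1,3-dioxolan-2-ylmethyl)-3-methylcyclopent-1-en-1-yl]oxy}triethylsilane
Conditions: Me3Al (3 equiv), Cu(OTf)2 (5 mol %), chiral sulfonate-bearing NHC–Ag complex (2.5 mol %), THF, −78 °C; then TESOTf, −78 → 0 °C
Reagents that add atoms: Me3Al, C[Al](C)C; TESOTf, CC[Si](CC)(CC)OS(=O)(=O)C(F)(F)F
Why: Cu–NHC-catalysed asymmetric conjugate addition sets the quaternary C8a (R) under catalyst control, and O-silylation stores the aluminium enolate regiospecifically on the hindered α-carbon.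

Step 3
Reactants: 7, 3-bromobut-3-en-1-ol
Product: 8, 3-bromobut-3-enal (used immediately as a cold CH2Cl2 solution)
Conditions: Dess–Martin periodinane, NaHCO3, CH2Cl2, 0 °C
Reagents that add atoms: none
Why: Buffered, non-basic Dess–Martin oxidation should give the β,γ-unsaturated aldehyde without isomerisation to the conjugated enal.

Step 4
Reactants: 6; 8
Product: 9, (2S,3R)-2-[(1S)-3-bromo-1-hydroxybut-3-en-1-yl]-3-(1,3-dioxolan-2-ylmethyl)-3-methylcyclopentan-1-one (side chain cis to the methyl, trans to the dioxolanylmethyl arm)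
Conditions: MeLi, THF, 0 °C; ZnCl2, −78 °C; then 8, −78 °C, 20 min; AcOH quench at −78 °C
Reagents that add atoms: 8, C=C(Br)CC=O
Why: MeLi unmasks the regiodefined enolate, whose (E)-geometry gives the anti aldol via a Zimmerman–Traxler chair; attack anti to the larger dioxolanylmethyl arm sets C3a (S) and C4 (S).

Step 5
Reactants: 9; 10, isopropylmagnesium chloride
Product: 11, (1R,2S,3R)-2-[(1S)-3-bromo-1-hydroxybut-3-en-1-yl]-3-(1,3-dioxolan-2-ylmethyl)-3-methyl-1-(propan-2-yl)cyclopentan-1-ol (tertiary OH cis to the C2 side chain)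
Conditions: iPrMgCl (4 equiv), anhydrous CeCl3 (4 equiv), THF, −78 → −30 °C
Reagents that add atoms: iPrMgCl, CC(C)[Mg]Cl
Why: Organocerium (Imamoto) 1,2-addition suppresses enolisation, retro-aldol and Br/Mg exchange; isopropyl adds to the ketone face anti to the adjacent C2 side chain, giving the 3R carbinol.

Step 6
Reactants: 11; 12, 4-[(tert-butyldimethylsilyl)oxy]benzoic acid
Product: 13, (1S)-3-bromo-1-[(1S,2R,5R)-2-(1,3-dioxolan-2-ylmethyl)-5-hydroxy-2-methyl-5-(propan-2-yl)cyclopentyl]but-3-en-1-yl 4-[(tert-butyldimethylsilyl)oxy]benzoate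
Conditions: 12, 2,4,6-trichlorobenzoyl chloride, Et3N, toluene, rt; then 11, DMAP, rt → 45 °C
Reagents that add atoms: 12, CC(C)(C)[Si](C)(C)Oc1ccc(cc1)C(=O)O
Why: Yamaguchi esterification acylates only the secondary alcohol (the tertiary carbinol is inert) with retention at C4.

Step 7
Reactants: 13
Product: 14, (1S)-3-bromo-1-[(1S,2R,5R)-5-hydroxy-2-methyl-2-(2-oxoethyl)-5-(propan-2-yl)cyclopentyl]but-3-en-1-yl 4-[(tert-butyldimethylsilyl)oxy]benzoate
Conditions: PPTS (0.3 equiv), acetone/H2O 9:1, 55 °C
Reagents that add atoms: water, O (aldehyde oxygen)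
Why: Mild acid hydrolysis of the dioxolane frees the aldehyde while the aryl silyl ether, ester, vinyl bromide and tertiary alcohol survive; the tertiary OH is trans to the CH2CHO arm, so no lactol can form.

Step 8
Reactants: 14
Product: 15, (3R,3aS,4S,7S,8aR)-3,7-dihydroxy-8a-methyl-6-methylidene-3-(propan-2-yl)decahydroazulen-4-yl 4-[(tert-butyldimethylsilyl)oxy]benzoate
Conditions: CrCl2 (8 equiv), NiCl2 (0.1 equiv), degassed DMF/THF, 0.005 M, rt
Reagents that add atoms: none
Why: Intramolecular Nozaki–Hiyama–Kishi reaction closes the seven-membered ring and gives the exocyclic-methylene allylic alcohol directly; the 7S (α, equatorial) alcohol is expected from a TS with the O–Cr pseudo-equatorial, trans-1,3 to the angular methyl.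

Step 9
Reactants: 15
Product: 16, ferugin
Conditions: TBAF/AcOH (1:1, 1.2 equiv), THF, 0 °C
Reagents that add atoms: none
Why: Buffered fluoride cleaves the phenolic Si–O bond selectively, leaving the benzoate, the allylic alcohol and the exocyclic alkene untouched; no stereocentre is affected.

**Compound list**

1 | 3-ethoxycyclopent-2-en-1-one | CCOC1=CC(=O)CC1 | starting material
2 | (1,3-dioxolan-2-ylmethyl)magnesium bromide | Br[Mg]CC1OCCO1 | starting material
3 | 3-(1,3-dioxolan-2-ylmethyl)cyclopent-2-en-1-one | O=C1C=C(CC2OCCO2)CC1 | intermediate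
4 | trimethylaluminium | C[Al](C)C | starting material
5 | triethylsilyl trifluoromethanesulfonate | CC[Si](CC)(CC)OS(=O)(=O)C(F)(F)F | starting material
6 | (R)-{[3-(1,3-dioxolan-2-ylmethyl)-3-methylcyclopent-1-en-1-yl]oxy}triethylsilane | CC[Si](CC)(CC)OC1=C[C@](C)(CC1)CC1OCCO1 | intermediate
7 | 3-bromobut-3-en-1-ol | C=C(Br)CCO | starting material
8 | 3-bromobut-3-enal | C=C(Br)CC=O | intermediate
9 | (2S,3R)-2-[(1S)-3-bromo-1-hydroxybut-3-en-1-yl]-3-(1,3-dioxolan-2-ylmethyl)-3-methylcyclopentan-1-one | C=C(Br)C[C@H](O)[C@@H]1[C@](C)(CCC1=O)CC1OCCO1 | intermediate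
10 | isopropylmagnesium chloride | CC(C)[Mg]Cl | starting material
11 | (1R,2S,3R)-2-[(1S)-3-bromo-1-hydroxybut-3-en-1-yl]-3-(1,3-dioxolan-2-ylmethyl)-3-methyl-1-(propan-2-yl)cyclopentan-1-ol | C=C(Br)C[C@H](O)[C@@H]1[C@](C)(CC[C@@]1(O)C(C)C)CC1OCCO1 | intermediate
12 | 4-[(tert-butyldimethylsilyl)oxy]benzoic acid | CC(C)(C)[Si](C)(C)Oc1ccc(cc1)C(=O)O | starting material
13 | (1S)-3-bromo-1-[(1S,2R,5R)-2-(1,3-dioxolan-2-ylmethyl)-5-hydroxy-2-methyl-5-(propan-2-yl)cyclopentyl]but-3-en-1-yl 4-[(tert-butyldimethylsilyl)oxy]benzoate | C=C(Br)C[C@H](OC(=O)c1ccc(O[Si](C)(C)C(C)(C)C)cc1)[C@@H]1[C@](C)(CC[C@@]1(O)C(C)C)CC1OCCO1 | intermediate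
14 | (1S)-3-bromo-1-[(1S,2R,5R)-5-hydroxy-2-methyl-2-(2-oxoethyl)-5-(propan-2-yl)cyclopentyl]but-3-en-1-yl 4-[(tert-butyldimethylsilyl)oxy]benzoate | C=C(Br)C[C@H](OC(=O)c1ccc(O[Si](C)(C)C(C)(C)C)cc1)[C@@H]1[C@](C)(CC[C@@]1(O)C(C)C)CC=O | intermediate
15 | (3R,3aS,4S,7S,8aR)-3,7-dihydroxy-8a-methyl-6-methylidene-3-(propan-2-yl)decahydroazulen-4-yl 4-[(tert-butyldimethylsilyl)oxy]benzoate | C=C1C[C@H](OC(=O)c2ccc(O[Si](C)(C)C(C)(C)C)cc2)[C@@H]2[C@](C)(CC[C@@]2(O)C(C)C)C[C@@H]1O | intermediate
16 | ferugin, (3R,3aS,4S,7S,8aR)-3,7-dihydroxy-8a-methyl-6-methylidene-3-(propan-2-yl)decahydroazulen-4-yl 4-hydroxybenzoate | C=C1C[C@H](OC(=O)c2ccc(O)cc2)[C@@H]2[C@](C)(CC[C@@]2(O)C(C)C)C[C@@H]1O | target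

**Step count**
- Total steps: 9
- Longest linear sequence: 8 (steps 1, 2, 4, 5, 6, 7, 8, 9 from compound 1)

**Three steps most likely to fail, with fallbacks**

1. Step 4 (aldol). The aldehyde 8 is labile, and two selectivities are needed at once: the face of the enolate (Me versus CH2-dioxolanyl on the neighbouring quaternary carbon) and anti versus syn at the carbinol.
   - Fallback for the aldehyde and the carbinol: install the carbinol carbon as a formyl equivalent (6 + HC(OMe)3/TMSOTf gives the α-dimethoxymethyl ketone). Add isopropyl, release the β-hydroxy aldehyde, and build the C4–C5 bond by chelation-controlled 2-bromoallylation (2,3-dibromopropene/In, or 2-bromoallyl-TMS/MgBr2). This gives the same anti relationship and avoids 8.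
   - Fallback for the facial selectivity: swap the conjugate-addition partners (3-methylcyclopent-2-enone plus 1-(trimethylsilyl)vinyl–Al(iBu)2, same Cu–NHC catalysis) so the quaternary carbon carries a much bulkier group. The aldehyde arm is then made by protodesilylation, hydroboration and oxidation.

2. Step 5 (isopropyl addition to a hindered, enolisable β-hydroxy ketone). Retro-aldol, reduction or enolisation could compete.
   - Fallback: on the acetal-ketone of fallback 1, which has no other alkene or halide, add 2-propenyl-MgBr/CeCl3 (no β-hydride, less basic) and hydrogenate the isopropenyl group before the bromoalkene is introduced.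

3. Step 8 (NHK closure of the seven-membered ring and C7 configuration).
   - Fallback: close the ring by ring-closing metathesis instead. Convert the C8a arm to allyl (Wittig on the aldehyde) and use a methallyl carbinol arm (aldol with 3-methylbut-3-enal); Grubbs II then gives the ferutinin-type endocyclic trisubstituted alkene. α-Face epoxidation followed by epoxide-to-allylic-alcohol isomerisation (LiNEt2 or Et2Al-TMP) gives the 6-methylidene-7α-ol, with the C7 configuration fixed by the epoxide.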